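The earlier runs and the new flask are simulated on assumed constants.

3 questions stand on one flask, and I take them with one count: the turnovers to target that each catalyst makes before it is lost.

- red: starting material 10 mM; second substrate 1 equiv; reagent 1.2 equiv; protic impurity 3 mM; capture agent 3 mM; free catalyst 5 mol% (in portions, 3); the very flask that is asked about, followed so far; portions every 3.0 min
- flask: starting material 10 mM; second substrate 1.00 equiv; reagent 1.20 equiv; protic impurity 3.00 mM; capture agent 3.00 mM; free catalyst 5 mol% (in portions, 3); time 2.0 h; the portions of free catalyst follow each other after 3.0 min, the first at the start

red run (percent of the starting material charged)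

| time / min | starting material / % | target / % |
|---|---|---|
| 4.00 | 94.5 | 5.2 |
| 12.0 | 79.2 | 17.0 |
| 20.0 | 73.4 | 22.6 |
| 30.0 | 70.9 | 24.7 |
| 50.0 | 69.6 | 24.8 |
| 60.0 | 69.9 | 24.8 |

(each reading ± 0.5 percentage points)

* part of the starting material gone at 2.0 h
* the target standing at 2.0 h, as a percentage of the starting material charged
* the trapped intermediate standing at 2.0 h, as a percentage of the starting material charged

The red run is the flask asked about, so I need no transfer between conditions, but I must know whether it still moves, and from 30.0 min to 50.0 min the target differs by 0.1 percentage points against a scatter of 0.5 points. So the target in the red run reads as stopped within that scatter, yet the red run holds more starting material than target, which turns my suspicion to the catalyst.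

Dividing the plateau target by the loading gives 4.96, and this is my quantity N, the turnover number, target made per catalyst charged. The mass-balance gap in the last reading of the red run is 5.30%, close to the loading of 5 mol%, so I read each catalyst as ending trapped with one starting material on it.

My reckoning for 2.0 h is therefore N times the loading as target, 24.8%, the loading itself as trapped intermediate, and N plus one times the loading as conversion, 29.8%. The forecast gives 30.5%, 24.9% and 5.6%, saying “The catalyst has evidently been consumed”, and its conversion lies 0.7 points above mine.

    second substrate + free catalyst ⇌ catalyst intermediate B (K = 68.0 M⁻¹, k = 3.10 M⁻¹ s⁻¹)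
    reagent + catalyst intermediate A → free catalyst + target (k = 4.80 M⁻¹ s⁻¹)
    starting material + free catalyst ⇌ catalyst intermediate A (K = 12000 M⁻¹, k = 2.50 M⁻¹ s⁻¹)
    second substrate + protic impurity → quenched substrate (k = 0.330 M⁻¹ s⁻¹)
    catalyst intermediate A + capture agent → trapped intermediate (k = 3.50 M⁻¹ s⁻¹)
    reagent + catalyst intermediate B → free catalyst + second product (k = 1.50 M⁻¹ s⁻¹)

At 2.0 h the flask has lost 30.5% of its starting material and stands at 25.5% target and 5.00% trapped intermediate, which by then holds >99.9% of the catalyst charged. Its target divided by its loading gives 5.10 turnovers, against the 4.96 read from the plateau. The neighbour flask charged with 12 mol% of free catalyst, its other charges as in the recipe, is the further case: N times that loading reckons 59.5% target, and the neighbour stands at 54.5%.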